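**Analysis of the target**

Target 13 is a depside: two benzene rings joined by one aryl ester, with no stereocentre and no fused ring. Ring A (C1'–C6') is the acyl half and carries the ester carbonyl C7' on C1', a heptyl chain on C2' and methoxy groups on C4' and C6'. Ring B (C1–C6) is the phenol half and carries the free carboxyl C7 on C1, a methoxy group on C2, the ester oxygen on C4 and a pentyl chain on C6. Both rings are alkylresorcylates; in ring A the carbons C7', C6', C4' and C2' are the four oxidised carbons of a folded 3,5,7-trioxotetradecanoyl chain, and C1'–C2' is its aldol bond. This is the feature the route is built on. The aryl ester C7'(=O)–O–C4 is an activated ester that will not survive hydroxide or alkoxide, so the acid at C7 cannot be released by saponification, and the electron-rich, doubly ortho-substituted acid of ring B decarboxylates in hot acid. C7' is flanked by two ortho substituents, which makes classical esterification of a ring A acid slow. Of the four phenolic oxygens three end as methyl ethers and one as the ester, which in a fragment approach forces a protecting-group sequence on ring B.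

**Retrosynthetic reasoning**

13 ⇒ 12. The O–CH2Ph bond of a benzyl ester at C7 is cut. A benzyl ester is chosen because its hydrogenolysis is neutral and leaves the depside ester untouched.

12 ⇒ 11. The three O–CH3 bonds (oxygens on C4', C6' and C2) are cut together. The only phenolic oxygen of the target that is not methylated is the acylated one on C4. If the depside bond exists before methylation, one exhaustive O-methylation sets all three ethers and no protecting group is needed to tell the oxygens apart.

11 ⇒ 6 + 8 (key disconnection). Two bonds are cut: the ester bond C7'–O(C4) and the ring bond C1'–C2'. This opens ring A to the aryl triketo ester 10, which comes from acylketene 9 and the free C4–OH of 8; 9 comes from diketo-dioxinone 6 by cycloreversion. The cut is made here because the acylating species is then an unhindered ketene instead of a doubly ortho-substituted benzoic acid. The two ortho substituents arise only after the ester bond exists, and the chain folding places the heptyl group next to C7' with no regiochemical question. The forward reaction must acylate the oxygen on C4 and not the one on C2, and must close by aldol addition and not by acyl substitution.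

8 ⇒ 7. The benzyl ester bond is cut back to purchasable acid 7; the forward step is a carboxylate-selective O-benzylation.

6 ⇒ 3 + 4 (via 5). The bond between C3 and C4 of the 2,4-dioxoundecyl side chain is cut (Claisen disconnection). The forward step acylates the terminal carbon of the dianion of 3 with acyl imidazole 5, made in the flask from acid chloride 4.

3 ⇒ 1 + 2. The bond between the exocyclic carbon on C6 of the dioxinone and the acetyl carbonyl is cut; the forward step is a γ-acylation of the dienolate of 1 with 2. The key-step precursor 6 is thus two Claisen steps from a commodity dioxinone.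

**Alternatives that were turned down**

Alternative 1: the textbook route cuts only the depside bond C7'–O. The forward key step is a mixed-anhydride esterification of 2-heptyl-4,6-dimethoxybenzoic acid A1 with benzyl 4-hydroxy-2-methoxy-6-pentylbenzoate A2, followed by hydrogenolysis. It was turned down on step economy and on structure. A1 needs chain attachment to a 3,5-dimethoxyphenyl unit, a formylation with a regiochemical choice between the position next to the heptyl group and the position between the two methoxy groups, and an oxidation. A2 needs a protect–methylate–deprotect sequence to tell the oxygens on C2 and C4 apart. The key step then forms one bond at a carbonyl flanked by two ortho groups, and the route runs to about ten steps.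

Alternative 2: ring A is built by a Diels–Alder reaction and aromatisation, cutting C1'–C6' and C2'–C3'. The forward key step is cycloaddition of the alkynoate benzyl 4-(dec-2-ynoyloxy)-2-methoxy-6-pentylbenzoate A3 with 1,3-dimethoxy-1-(trimethylsilyloxy)buta-1,3-diene A4, then loss of the silyloxy group to give 12 with both ring A ethers in place. It was turned down because a β-alkyl ynoate is a weak dienophile and needs high temperature. The ketene acetal terminus of A4 is a strong nucleophile and the aryl ester of A3 an activated acyl donor, so conjugate addition without ring closure and acyl substitution with release of A2 should compete. A3 also still requires A2 and its protecting-group sequence, and A4 must be made separately.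

Alternative 3: a carbonylative three-component coupling cuts C1'–C7' and C7'–O. The forward key step is an aryloxycarbonylation of 1-heptyl-2-iodo-3,5-dimethoxybenzene A5 with phenol A2 under zerovalent palladium catalysis, giving 12. It was turned down because oxidative addition at an iodide flanked by heptyl and methoxy is slow. The doubly ortho-substituted acyl-palladium intermediate would meet a weakly nucleophilic phenol that bears a para ester, so decarbonylation and reduction should compete. A5 needs a regioselective iodination and A2 again needs protecting groups, so nothing is saved.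

Key step: step 4

Remark on the chemistry: olivetolic acid 7 is taken as a catalogue compound; lithium enolates and phenoxides formed by deprotonation are treated as forms of the numbered compounds and get no numbers of their own.

**Route**

Step 1
Reactants: 1 2,2,6-trimethyl-4H-1,3-dioxin-4-one; 2 acetyl chloride
Product: 3 keto-dioxinone 2,2-dimethyl-6-(2-oxopropyl)-4H-1,3-dioxin-4-one
Conditions: 1 (2.0 equiv), LiHMDS (2.1 equiv), THF, −78 °C; then 2 (1.0 equiv), −78 °C; aq. NH4Cl
Reagents that add atoms: none
Why: Vinylogous Claisen condensation: the lithium dienolate of 1 is acylated at its exocyclic γ-carbon by 2. The dienolate is used in twofold excess because 3 is more acidic than 1 and consumes one equivalent; the low temperature should suppress O-acylation and opening of the dioxinone.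

Step 2
Reactants: 3 keto-dioxinone 2,2-dimethyl-6-(2-oxopropyl)-4H-1,3-dioxin-4-one; 4 octanoyl chloride
Product: 6 diketo-dioxinone 6-(2,4-dioxoundecyl)-2,2-dimethyl-4H-1,3-dioxin-4-one, via 1-octanoylimidazole 5 (not isolated)
Conditions: 4, imidazole (2.0 equiv), THF, 0 → 23 °C, filter; 3 (2.0 equiv), LDA (4.1 equiv), THF, −78 °C; add filtrate of 5 (1.0 equiv), −78 → −40 °C; aq. HCl to pH 3
Reagents that add atoms: none
Why: Claisen acylation of a 1,3-dicarbonyl dianion: the terminal, more basic carbanion of the dianion of 3 attacks acyl imidazole 5. The imidazolium chloride is filtered off so that no N–H acid reaches the dianion, and the dianion is in excess because 6 is deprotonated as it forms.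

Step 3
Reactants: 7 olivetolic acid (2,4-dihydroxy-6-pentylbenzoic acid)
Product: 8 benzyl 2,4-dihydroxy-6-pentylbenzoate
Conditions: BnBr (1.05 equiv), KHCO3 (1.2 equiv), DMF, 23 °C
Reagents that add atoms: benzyl bromide, BrCc1ccccc1
Why: SN2 O-alkylation of the carboxylate, the only group that hydrogencarbonate ionises, so both phenols stay free. The step is run at room temperature because 7 decarboxylates on heating.

Step 4
Reactants: 6 diketo-dioxinone 6-(2,4-dioxoundecyl)-2,2-dimethyl-4H-1,3-dioxin-4-one; 8 benzyl 2,4-dihydroxy-6-pentylbenzoate
Product: 11 benzyl 4-[(2-heptyl-4,6-dihydroxybenzoyl)oxy]-2-hydroxy-6-pentylbenzoate, via acylketene 9 (not isolated), via aryl triketo ester 10 (not isolated)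
Conditions: 8 (2.0 equiv), PhMe (0.1 M), 110 °C; cool; Et3N (0.5 equiv), CH2Cl2, 0 → 23 °C; filtration through silica gel
Reagents that add atoms: none
Why: Proposed new method: heating 6 causes a retro-hetero-Diels–Alder loss of acetone to acylketene 9, which the non-chelated C4–OH of 8 should capture by a concerted six-centre addition across the ketene and the acyl oxygen to give aryl triketo ester 10; the amine base then ionises chain C2 (between the aryl ester and the C3 ketone), which adds to the chain C7 ketone and forms the C1'–C2' bond, and base-catalysed dehydration and enolisation give the aromatic ring. The closest known reaction type is the one-pot thermolysis of diketo-dioxinones with aliphatic alcohols followed by aldol aromatisation to alkyl resorcylates, together with the known capture of dioxinone-derived acylketenes by phenols to give aryl acetoacetates; new here is that the trapping alcohol is a phenol and that an aryl triketo ester is carried through the aromatisation. The one ring closed is carbocyclic ring A, by a 6-(enolexo)-exo-trig aldol closure, and no stereocentre is formed. Two selectivities are needed. Between the two hydroxyls of 8, the hydrogen bond of the ring B C2–OH to the ester carbonyl and its ortho ester neighbour should leave C4–OH as the only nucleophilic phenol. The aldol closure must beat Claisen closure (chain C6 onto the ester carbon with loss of the phenol) and lactonisation to a pyranone: ionisation at chain C2 makes the ester carbonyl part of an enolate and so less electrophilic, the base is weak and non-nucleophilic, no alcohol solvent is present and the closure is run cold. In one flask the step forms C7'–O and C1'–C2', and the ester carbonyl becomes flanked by two ortho groups only after the ester bond exists.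

Step 5
Reactants: 11 benzyl 4-[(2-heptyl-4,6-dihydroxybenzoyl)oxy]-2-hydroxy-6-pentylbenzoate
Product: 12 benzyl 4-[(2-heptyl-4,6-dimethoxybenzoyl)oxy]-2-methoxy-6-pentylbenzoate
Conditions: MeI (10 equiv), K2CO3 (6 equiv), acetone, 56 °C
Reagents that add atoms: iodomethane, CI
Why: Williamson ether synthesis on three phenols at once; the two hydrogen-bonded ones (on C6' and on C2) need excess reagent and reflux. Both ester carbonyls are flanked by two ortho substituents, so attack of phenoxide or carbonate on them should be slow.

Step 6
Reactants: 12 benzyl 4-[(2-heptyl-4,6-dimethoxybenzoyl)oxy]-2-methoxy-6-pentylbenzoate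
Product: 13 4-[(2-heptyl-4,6-dimethoxybenzoyl)oxy]-2-methoxy-6-pentylbenzoic acid (target)
Conditions: H2 (1 atm), Pd/C (10 wt% Pd), EtOAc, 23 °C
Reagents that add atoms: none
Why: Catalytic hydrogenolysis of the benzylic C–O bond under neutral conditions; the aryl ester and the methyl ethers are inert to it, and no saponification is needed.

**Compound list**

1 | 2,2,6-trimethyl-4H-1,3-dioxin-4-one | CC1=CC(=O)OC(C)(C)O1 | starting material
2 | acetyl chloride | CC(=O)Cl | starting material
3 | 2,2-dimethyl-6-(2-oxopropyl)-4H-1,3-dioxin-4-one (keto-dioxinone) | CC(=O)CC1=CC(=O)OC(C)(C)O1 | intermediate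
4 | octanoyl chloride | CCCCCCCC(=O)Cl | starting material
5 | 1-octanoylimidazole | CCCCCCCC(=O)n1ccnc1 | intermediate (not isolated)
6 | 6-(2,4-dioxoundecyl)-2,2-dimethyl-4H-1,3-dioxin-4-one (diketo-dioxinone) | CCCCCCCC(=O)CC(=O)CC1=CC(=O)OC(C)(C)O1 | intermediate
7 | olivetolic acid (2,4-dihydroxy-6-pentylbenzoic acid) | CCCCCc1cc(O)cc(O)c1C(=O)O | starting material
8 | benzyl 2,4-dihydroxy-6-pentylbenzoate | CCCCCc1cc(O)cc(O)c1C(=O)OCc1ccccc1 | intermediate
9 | 3,5,7-trioxotetradec-1-en-1-one (acylketene) | CCCCCCCC(=O)CC(=O)CC(=O)C=C=O | intermediate (not isolated)
10 | benzyl 2-hydroxy-6-pentyl-4-[(3,5,7-trioxotetradecanoyl)oxy]benzoate (aryl triketo ester) | CCCCCCCC(=O)CC(=O)CC(=O)CC(=O)Oc1cc(CCCCC)c(C(=O)OCc2ccccc2)c(O)c1 | intermediate (not isolated)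
11 | benzyl 4-[(2-heptyl-4,6-dihydroxybenzoyl)oxy]-2-hydroxy-6-pentylbenzoate | CCCCCCCc1cc(O)cc(O)c1C(=O)Oc1cc(CCCCC)c(C(=O)OCc2ccccc2)c(O)c1 | intermediate
12 | benzyl 4-[(2-heptyl-4,6-dimethoxybenzoyl)oxy]-2-methoxy-6-pentylbenzoate | CCCCCCCc1cc(OC)cc(OC)c1C(=O)Oc1cc(CCCCC)c(C(=O)OCc2ccccc2)c(OC)c1 | intermediate
13 | 4-[(2-heptyl-4,6-dimethoxybenzoyl)oxy]-2-methoxy-6-pentylbenzoic acid | CCCCCCCc1cc(OC)cc(OC)c1C(=O)Oc1cc(CCCCC)c(C(=O)O)c(OC)c1 | target

**Step count and least certain steps**

Total step count: 6. Longest linear sequence: 5 steps (steps 1, 2, 4, 5 and 6); step 3 is a one-step branch.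

Step 4 (key step, proposed new method). Three things may go wrong. The ketene may be captured by the enol oxygen of its own diketone (pyranone closure) before the less nucleophilic phenol adds. The aryl triketo ester may close by Claisen-type acyl substitution or lactonisation, or lose its phenoxide under base, each time releasing the phenol. Acylation may also occur at the chelated hydroxyl. The cause is that an aryl ester is a better leaving group than the alkyl esters on which the known sequence rests. The fallback uses known chemistry, sets out from 6 and 8 and rejoins at 12. Compound 6 is heated with benzyl alcohol in toluene and the alkyl triketo ester is aromatised with Cs2CO3 in methanol and then acid, which should give benzyl 2-heptyl-4,6-dihydroxybenzoate F1. Methylation (MeI, K2CO3, acetone) gives benzyl 2-heptyl-4,6-dimethoxybenzoate F2, and hydrogenolysis (H2, Pd/C) gives 2-heptyl-4,6-dimethoxybenzoic acid F3. F3 and 8 are joined with trifluoroacetic anhydride in toluene at 23 °C, which should acylate only the non-chelated hydroxyl and give benzyl 4-[(2-heptyl-4,6-dimethoxybenzoyl)oxy]-2-hydroxy-6-pentylbenzoate F4. Methylation of its one remaining phenol (MeI, K2CO3) gives 12.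

Step 2. O-acylation, double acylation, proton quench of the dianion by the more acidic product, or attack of the amide base on the dioxinone ring may lower the conversion. The fallback replaces the Claisen acylation by an aldol addition and an oxidation; it sets out from 3 and rejoins at 6. The dianion of 3 (LDA, THF, −78 °C) is added to octanal to give racemic 6-(4-hydroxy-2-oxoundecyl)-2,2-dimethyl-4H-1,3-dioxin-4-one F5, which Dess–Martin periodinane in CH2Cl2 oxidises to 6.

Step 5. Acyl transfer from the depside ester to a phenoxide or to carbonate, incomplete methylation of the two hydrogen-bonded hydroxyls, or C-methylation of the electron-rich ring A may occur. The fallback does no methylation once the depside bond exists; it sets out from 8 (and from 6 by way of F3) and rejoins at 12. Silylation of the non-chelated hydroxyl of 8 (TIPSCl, imidazole, DMF) gives benzyl 2-hydroxy-6-pentyl-4-[(triisopropylsilyl)oxy]benzoate F6. Methylation (MeI, K2CO3, acetone) gives benzyl 2-methoxy-6-pentyl-4-[(triisopropylsilyl)oxy]benzoate F7, and desilylation (TBAF, AcOH, THF) gives benzyl 4-hydroxy-2-methoxy-6-pentylbenzoate F8. F8 is then esterified with 2-heptyl-4,6-dimethoxybenzoic acid F3, made from 6 as described under step 4, using trifluoroacetic anhydride in toluene, to give 12 directly.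

Step 1. O-acylation of the dienolate, further acylation of the more acidic product and self-condensation may compete. The fallback replaces the acylation by a vinylogous Mukaiyama aldol addition and an oxidation; it sets out from 1 and rejoins at 3. Compound 1 is converted (LDA, TMSCl, THF, −78 °C) into [(2,2-dimethyl-6-methylidene-6H-1,3-dioxin-4-yl)oxy]trimethylsilane F9. Addition to acetaldehyde (BF3·OEt2, CH2Cl2, −78 °C) gives racemic 6-(2-hydroxypropyl)-2,2-dimethyl-4H-1,3-dioxin-4-one F10, which Dess–Martin periodinane oxidises to 3.

**Further compounds**

F1 | step 4 | benzyl 2-heptyl-4,6-dihydroxybenzoate | CCCCCCCc1cc(O)cc(O)c1C(=O)OCc1ccccc1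
F2 | step 4 | benzyl 2-heptyl-4,6-dimethoxybenzoate | CCCCCCCc1cc(OC)cc(OC)c1C(=O)OCc1ccccc1
F3 | step 4 | 2-heptyl-4,6-dimethoxybenzoic acid | CCCCCCCc1cc(OC)cc(OC)c1C(=O)O
F4 | step 4 | benzyl 4-[(2-heptyl-4,6-dimethoxybenzoyl)oxy]-2-hydroxy-6-pentylbenzoate | CCCCCCCc1cc(OC)cc(OC)c1C(=O)Oc1cc(CCCCC)c(C(=O)OCc2ccccc2)c(O)c1
F5 | step 2 | 6-(4-hydroxy-2-oxoundecyl)-2,2-dimethyl-4H-1,3-dioxin-4-one (racemic) | CCCCCCCC(O)CC(=O)CC1=CC(=O)OC(C)(C)O1
F6 | step 5 | benzyl 2-hydroxy-6-pentyl-4-[(triisopropylsilyl)oxy]benzoate | CCCCCc1cc(O[Si](C(C)C)(C(C)C)C(C)C)cc(O)c1C(=O)OCc1ccccc1
F7 | step 5 | benzyl 2-methoxy-6-pentyl-4-[(triisopropylsilyl)oxy]benzoate | CCCCCc1cc(O[Si](C(C)C)(C(C)C)C(C)C)cc(OC)c1C(=O)OCc1ccccc1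
F8 | step 5 | benzyl 4-hydroxy-2-methoxy-6-pentylbenzoate | CCCCCc1cc(O)cc(OC)c1C(=O)OCc1ccccc1
F9 | step 1 | [(2,2-dimethyl-6-methylidene-6H-1,3-dioxin-4-yl)oxy]trimethylsilane | C=C1C=C(O[Si](C)(C)C)OC(C)(C)O1
F10 | step 1 | 6-(2-hydroxypropyl)-2,2-dimethyl-4H-1,3-dioxin-4-one (racemic) | CC(O)CC1=CC(=O)OC(C)(C)O1
A1 | alternative 1 | 2-heptyl-4,6-dimethoxybenzoic acid | CCCCCCCc1cc(OC)cc(OC)c1C(=O)O
A2 | alternative 1 | benzyl 4-hydroxy-2-methoxy-6-pentylbenzoate | CCCCCc1cc(O)cc(OC)c1C(=O)OCc1ccccc1
A3 | alternative 2 | benzyl 4-(dec-2-ynoyloxy)-2-methoxy-6-pentylbenzoate | CCCCCCCC#CC(=O)Oc1cc(CCCCC)c(C(=O)OCc2ccccc2)c(OC)c1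
A4 | alternative 2 | 1,3-dimethoxy-1-(trimethylsilyloxy)buta-1,3-diene | C=C(OC)C=C(OC)O[Si](C)(C)C
A5 | alternative 3 | 1-heptyl-2-iodo-3,5-dimethoxybenzene | CCCCCCCc1cc(OC)cc(OC)c1I
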